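The readings were computed with constants of no real substance, noise included.

A decade is the unit here: one tenfold fall of the substrate left. The decade time τ is the hours a flask needs for one decade, so a flask at time t has passed t/τ decades.

| setting | eta | alpha | flask |
|---|---|---|---|
| substrate | 0.052 M | 0.052 M | 0.052 M |
| gas phase | 24 mM (held) | 24 mM (held) | 24 mM (held) |
| catalyst | 0.5 mol% | 0.75 mol% | 1 mol% |
| remark | run made earlier | run made earlier |  |
| time |  |  | 15 h |

- eta (time / h: target / %): 0.667: 12.9; 1.33: 26.9; 2.50: 45.5; 5.00: 71.0; 10.0: 89.8
- alpha (time / h: target / %): 2.00: 50.8; 4.00: 76.6; 5.00: 83.9; 8.00: 92.8; 10.0: 94.7

(standard deviation of a reading: 0.3 percentage points)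

- at the start none of the gas phase is in solution

- east: doubling the amount of catalyst, all else as stated
- north: doubling the transfer coefficient of the gas phase, all else as stated
- west: doubling the saturation concentration of gas phase, all else as stated

* amount of target at 15 h, in percent of the substrate charged
* the change that raises the amount of target at 15 h, in percent of the substrate charged most ("none" if none brings more than 2 percentage points) (east / north / west / none)
* amount of target at 15 h, in percent of the substrate charged, after east

Two chemists dispute this flask, and both start from my reckoning of τ. In the eta run, 71.0% at 5.00 h is 0.538 decades, so τ is 9.30 h. In the alpha run, 76.6% at 4.00 h gives 6.34 h. The ratio of these times is 1.47, and the loadings stand at 1.50. So with the gas held, the substrate reads as pseudo-first-order, with τ inverse to catalyst concentration. The flask's decade time is then 4.65 h. Its 15 h make 3.23 decades, leaving 0.0595% of the substrate.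

The first chemist stops there and reads 99.9% target. The second objects with the alpha run. At 10.0 h τ promises 97.4%, but the reading is 94.7%. That shortfall of 2.7 percentage points is larger than the scatter. So target has a ceiling or a loss. The substrate reckoned as left in the flask is also smaller than the margin, so by this reckoning halving τ gains little.

The second chemist's number is the forecast: 95% (92.5% to 97.5%), best change none, and 92% after east (85% to 97.5%). At the asked time, it says, “it sits at that plateau or slightly beyond it”.

The flask gives 94.1%, best change none, and 93.7% after east. Its substrate stands at 0.0372% and its over-reaction product at 5.87%. The first view has its region early: at 1.50 h the flask holds 49.6% target and 0.181% over-reaction product.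

    gas phase ⇌ dissolved gas, rate k1*(csat - [dissolved gas]) (kL = 0.00250 s⁻¹)
    substrate + dissolved gas + catalyst → catalyst + target (k = 12.0 L² mol⁻² s⁻¹)
    target → over-reaction product (k = 1.30 × 10⁻⁶ s⁻¹)

The neighbouring flask has 0.013 M of substrate at the same loading, so its catalyst concentration is a quarter of the flask's. Reckoned inverse to that concentration, its τ is 18.6 h. Its 15 h make 0.806 decades, which leaves 15.6% of the substrate. The neighbour holds 14% substrate and 82.6% target.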